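## Retrosynthetic overview

1. Aspidin (20) is cut through two bonds of its non-aromatic six-membered ring: the bond from the butanoyl-bearing carbon to its hydroxylated neighbour, and the bond from the gem-dimethyl carbon to its hydroxylated neighbour. This is a [3+3] double C-acylation that joins a malonyl unit (the ring carbon carrying the arylmethyl group plus its two oxygenated neighbours) to the α- and α′-carbons of a masked 2-methylheptane-3,5-dione.
2. Enabling feature: the three oxygen-bearing carbons of that carbocycle are mutually 1,3,5, so carbonyl-level and enolisable ring carbons alternate. In addition, the phenol oxygen ortho to the CH2 bridge on the aromatic ring can hold one malonyl carbonyl as a six-membered lactone (an aryl ester), which the ring closure opens again.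
3. Dinucleophile 17: ynone 14 (pent-1-yne + 2-methylpropanoyl chloride) → pyrrolidine enaminone 15 → 1-amino-3-siloxydiene 17. The amine masks the butanoyl carbonyl, makes its α-carbon nucleophilic and leaves the isopropyl methine as the only α′-hydrogen.
4. Dielectrophile 11: 2-methylphloroglucinol (1) → formylation → para-O-methylation → butanoylation → Knoevenagel/lactonisation with Meldrum's acid → hydrogenation → acid chloride.
5. Ring order: the aromatic ring is bought; the temporary lactone ring is closed in step 4; the carbocycle is closed last, in step 10, in the same operation that opens the lactone and unmasks the butanoyl group.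

Key step: step 10

Remark on the chemistry: the target has no stereocentre. Enol/keto tautomers are drawn as in the target SMILES. Compounds 10, 11 and 18 carry one enolisable stereocentre and are used as racemates.

## Route

Step 1
Reactants: 1 2-methylbenzene-1,3,5-triol (2-methylphloroglucinol)
Product: 3 2,4,6-trihydroxy-3-methylbenzaldehyde, via aryl iminium chloride 2 (not isolated)
Conditions: (chloromethylene)dimethyliminium chloride (1.05 equiv), MeCN, 0 °C to rt; then H2O, 50 °C
Reagents that add atoms: (chloromethylene)dimethyliminium chloride, C[N+](C)=CCl.[Cl-]; water, O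
Why: Vilsmeier–Haack formylation: the two free ring positions of 1 are equivalent and the first iminium group deactivates the ring towards a second attack, so hydrolysis of 2 should give the mono-aldehyde as a single regioisomer; no stereocentre is formed.

Step 2
Reactants: 3 2,4,6-trihydroxy-3-methylbenzaldehyde
Product: 4 2,6-dihydroxy-4-methoxy-3-methylbenzaldehyde
Conditions: Me2SO4 (1.0 equiv), K2CO3 (1.0 equiv), acetone, 0 °C to rt
Reagents that add atoms: dimethyl sulfate, COS(=O)(=O)OC
Why: Williamson-type O-methylation under weak base: the hydroxyl para to the formyl group is the most acidic and the only one that cannot hydrogen-bond to the aldehyde, so one equivalent of dimethyl sulfate should alkylate it first (the preference known for 2,4,6-trihydroxyacetophenone), which places the methoxy group para to the future bridging carbon.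

Step 3
Reactants: 4 2,6-dihydroxy-4-methoxy-3-methylbenzaldehyde; 5 butanoyl chloride
Product: 6 3-butanoyl-2,6-dihydroxy-4-methoxy-5-methylbenzaldehyde
Conditions: TiCl4 (2.5 equiv), CH2Cl2, 0 °C to rt; aq. HCl work-up
Reagents that add atoms: none
Why: Friedel–Crafts acylation: the ring has a single unsubstituted carbon, ortho to the methoxy group and ortho/para to the two hydroxyls, so C-butanoylation can give only 6 (a phenyl ester formed first would reach the same product by Fries rearrangement under TiCl4).

Step 4
Reactants: 6 3-butanoyl-2,6-dihydroxy-4-methoxy-5-methylbenzaldehyde; 7 2,2-dimethyl-1,3-dioxane-4,6-dione (Meldrum's acid)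
Product: 9 6-butanoyl-5-hydroxy-7-methoxy-8-methyl-2-oxo-2H-chromene-3-carboxylic acid, via arylidene Meldrum's acid 8 (not isolated)
Conditions: piperidine (cat.), AcOH (cat.), EtOH, rt to 60 °C
Reagents that add atoms: none
Why: Knoevenagel condensation followed by lactonisation (the standard coumarin-3-carboxylic acid synthesis from salicylaldehydes): once the aldehyde has condensed, the hydroxyl next to the methyl group is no longer hydrogen-bonded and should attack a Meldrum's acid carbonyl with loss of acetone, while the other hydroxyl stays chelated to the butanoyl group; the regioisomeric lactone, if formed, would open to the same phenol in step 10.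

Step 5
Reactants: 9 6-butanoyl-5-hydroxy-7-methoxy-8-methyl-2-oxo-2H-chromene-3-carboxylic acid
Product: 10 6-butanoyl-5-hydroxy-7-methoxy-8-methyl-2-oxo-3,4-dihydro-2H-chromene-3-carboxylic acid (racemic)
Conditions: H2 (1 atm), 10% Pd/C, EtOAc, rt
Reagents that add atoms: none
Why: Heterogeneous catalytic hydrogenation: the electron-poor C3–C4 alkene of the coumarin should be reduced much faster than the chelated, doubly ortho-substituted aryl ketone or the arene; the new C3 stereocentre forms racemic and needs no control because it is enolisable and is erased in step 10.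

Step 6
Reactants: 10 6-butanoyl-5-hydroxy-7-methoxy-8-methyl-2-oxo-3,4-dihydro-2H-chromene-3-carboxylic acid
Product: 11 6-butanoyl-5-hydroxy-7-methoxy-8-methyl-2-oxo-3,4-dihydro-2H-chromene-3-carbonyl chloride (racemic)
Conditions: (COCl)2 (1.2 equiv), DMF (cat.), CH2Cl2, 0 °C to rt; evaporation with toluene, used crude
Reagents that add atoms: oxalyl chloride, O=C(Cl)C(=O)Cl
Why: Acid chloride formation through the catalytic chloroiminium (Vilsmeier-type) intermediate: the lactone is inert, the ring has no free position, and the remaining phenol is locked in a hydrogen bond to the butanoyl carbonyl between two ortho substituents, so it should not be acylated; C3 stays racemic.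

Step 7
Reactants: 12 pent-1-yne; 13 2-methylpropanoyl chloride
Product: 14 2-methyloct-4-yn-3-one
Conditions: PdCl2(PPh3)2 (2 mol %), CuI (4 mol %), Et3N (1.1 equiv), THF, rt
Reagents that add atoms: none
Why: Acyl Sonogashira coupling (copper acetylide transmetalation to an acylpalladium chloride) gives the ynone directly; the triple bond holds the future butanoyl carbonyl carbon at a masked oxidation level and leaves the isopropyl methine as the only C–H α to the ketone.

Step 8
Reactants: 14 2-methyloct-4-yn-3-one
Product: 15 (4E)-2-methyl-5-(pyrrolidin-1-yl)oct-4-en-3-one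
Conditions: pyrrolidine (1.05 equiv), EtOH, 0 °C to rt
Reagents that add atoms: pyrrolidine, C1CCNC1
Why: Aza-Michael addition of a secondary amine to an ynone, which is regiospecific for the β-carbon and should give the (E)-enaminone (vinylogous amide) under thermodynamic control.

Step 9
Reactants: 15 (4E)-2-methyl-5-(pyrrolidin-1-yl)oct-4-en-3-one
Product: 17 1-[(4E)-3-[(tert-butyldimethylsilyl)oxy]-2-methylocta-2,4-dien-5-yl]pyrrolidine, via lithium dienolate 16 (not isolated)
Conditions: LiN(i-Pr)2 (1.1 equiv), THF, −78 °C; TBSCl (1.2 equiv), −78 °C to rt; pentane, filtration under argon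
Reagents that add atoms: tert-butyl(chloro)dimethylsilane, CC(C)(C)[Si](C)(C)Cl; lithium diisopropylamide, CC(C)[N-]C(C)C.[Li+] (lithium of 16 only)
Why: Kinetic α′-deprotonation of a vinylogous amide and O-silylation, the standard preparation of 1-amino-3-siloxy-1,3-dienes: the lithium amide bound to the carbonyl oxygen should remove the only α′-hydrogen (the isopropyl methine) faster than the remote γ-hydrogens of the propyl group, giving a diene whose two nucleophilic carbons are the future gem-dimethyl carbon and the enamine β-carbon.

Step 10
Reactants: 11 6-butanoyl-5-hydroxy-7-methoxy-8-methyl-2-oxo-3,4-dihydro-2H-chromene-3-carbonyl chloride; 17 1-[(4E)-3-[(tert-butyldimethylsilyl)oxy]-2-methylocta-2,4-dien-5-yl]pyrrolidine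
Product: 20 aspidin, via acylated enaminone lactone 18 (not isolated), via cyclised enaminone trione 19 (not isolated)
Conditions: CH2Cl2, −78 °C to 0 °C; then Et3N (2 equiv), DMAP (0.2 equiv), 0 °C to 40 °C; then 1 M aq. HCl, THF, rt to 40 °C
Reagents that add atoms: water, O
Why: Proposed new method: a [3+3] double C-acylation in which the silyl enol ether terminus of 17 (the future gem-dimethyl carbon) attacks the acid chloride of 11 in a Mukaiyama-type acylation with loss of TBSCl to give β-keto lactone 18, whose acidic malonyl C–H is then removed by Et3N/DMAP so that the lactone opens by E1cB to an aryloxide-tethered acylketene (or is attacked directly) and the enaminone β-carbon closes the carbocycle to 19, freeing the phenol, before aqueous acid hydrolyses the twisted tertiary enaminone to the butanoyl group. The closest known reactions are the Effenberger cyclisation of enol ethers with malonyl dichloride to cyclohexane-1,3,5-triones, the [3+3] cyclisations of 1,3-bis(silyloxy)-1,3-dienes with 1,3-dielectrophiles, and the E1cB acyl transfer of aryl β-keto esters. The six-membered carbocycle closes in a 6-exo-trig mode on the lactone carbonyl (6-exo-dig if the ketene is the electrophile), and the lactone ring is opened in the same event. No stereocentre is created: the labile C3 centre of 11 becomes an sp2 enol carbon and the target is achiral. The step needs C- over O-acylation and the right pair of nucleophilic carbons: the diene offers only two carbon nucleophiles, the propyl CH2 is not activated, the acid chloride is far more reactive than the lactone so the two acylations are ordered, and O-acylated enaminones or aryl esters are themselves acyl donors that should funnel under DMAP to the C-acylated triketone enolate as the thermodynamic sink. If the enamine carbon reacts first, the same ring results with the two acyl carbons exchanged, which is a degenerate outcome.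

## Compound list

1 | 2-methylbenzene-1,3,5-triol | Cc1c(O)cc(O)cc1O | starting material
2 | N,N-dimethyl-1-(2,4,6-trihydroxy-3-methylphenyl)methaniminium chloride | C[N+](C)=Cc1c(O)cc(O)c(C)c1O.[Cl-] | intermediate
3 | 2,4,6-trihydroxy-3-methylbenzaldehyde | O=Cc1c(O)cc(O)c(C)c1O | intermediate
4 | 2,6-dihydroxy-4-methoxy-3-methylbenzaldehyde | O=Cc1c(O)cc(OC)c(C)c1O | intermediate
5 | butanoyl chloride | CCCC(=O)Cl | starting material
6 | 3-butanoyl-2,6-dihydroxy-4-methoxy-5-methylbenzaldehyde | O=Cc1c(O)c(C(=O)CCC)c(OC)c(C)c1O | intermediate
7 | 2,2-dimethyl-1,3-dioxane-4,6-dione (Meldrum's acid) | CC1(C)OC(=O)CC(=O)O1 | starting material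
8 | 5-[(3-butanoyl-2,6-dihydroxy-4-methoxy-5-methylphenyl)methylidene]-2,2-dimethyl-1,3-dioxane-4,6-dione | CCCC(=O)c1c(O)c(C=C2C(=O)OC(C)(C)OC2=O)c(O)c(C)c1OC | intermediate
9 | 6-butanoyl-5-hydroxy-7-methoxy-8-methyl-2-oxo-2H-chromene-3-carboxylic acid | CCCC(=O)c1c(O)c2C=C(C(=O)O)C(=O)Oc2c(C)c1OC | intermediate
10 | 6-butanoyl-5-hydroxy-7-methoxy-8-methyl-2-oxo-3,4-dihydro-2H-chromene-3-carboxylic acid (racemic) | CCCC(=O)c1c(O)c2CC(C(=O)O)C(=O)Oc2c(C)c1OC | intermediate
11 | 6-butanoyl-5-hydroxy-7-methoxy-8-methyl-2-oxo-3,4-dihydro-2H-chromene-3-carbonyl chloride (racemic) | CCCC(=O)c1c(O)c2CC(C(=O)Cl)C(=O)Oc2c(C)c1OC | intermediate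
12 | pent-1-yne | CCCC#C | starting material
13 | 2-methylpropanoyl chloride | CC(C)C(=O)Cl | starting material
14 | 2-methyloct-4-yn-3-one | CCCC#CC(=O)C(C)C | intermediate
15 | (4E)-2-methyl-5-(pyrrolidin-1-yl)oct-4-en-3-one | CC(C)C(=O)/C=C(\CCC)N1CCCC1 | intermediate
16 | lithium (4E)-2-methyl-5-(pyrrolidin-1-yl)octa-2,4-dien-3-olate | [Li+].CC(C)=C([O-])/C=C(\CCC)N1CCCC1 | intermediate
17 | 1-[(4E)-3-[(tert-butyldimethylsilyl)oxy]-2-methylocta-2,4-dien-5-yl]pyrrolidine | CC(C)=C(O[Si](C)(C)C(C)(C)C)/C=C(\CCC)N1CCCC1 | intermediate
18 | 6-butanoyl-3-[(4E)-2,2-dimethyl-3-oxo-5-(pyrrolidin-1-yl)oct-4-enoyl]-5-hydroxy-7-methoxy-8-methyl-3,4-dihydro-2H-chromen-2-one (racemic) | CCCC(=O)c1c(O)c2CC(C(=O)C(C)(C)C(=O)/C=C(\CCC)N3CCCC3)C(=O)Oc2c(C)c1OC | intermediate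
19 | 4-[(3-butanoyl-2,6-dihydroxy-4-methoxy-5-methylphenyl)methyl]-5-hydroxy-6,6-dimethyl-2-[1-(pyrrolidin-1-yl)butylidene]cyclohex-4-ene-1,3-dione | CCCC(N1CCCC1)=C1C(=O)C(Cc2c(O)c(C)c(OC)c(C(=O)CCC)c2O)=C(O)C(C)(C)C1=O | intermediate
20 | aspidin, 2-butanoyl-4-[(3-butanoyl-2,6-dihydroxy-4-methoxy-5-methylphenyl)methyl]-3,5-dihydroxy-6,6-dimethylcyclohexa-2,4-dien-1-one | CCCC(=O)C1=C(O)C(Cc2c(O)c(C)c(OC)c(C(=O)CCC)c2O)=C(O)C(C)(C)C1=O | target

## Step count and risks

Total steps: 10. Longest linear sequence: 7 (steps 1 to 6, then step 10); the second branch is steps 7 to 9.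

The three steps most likely to fail:

Step 10 (Proposed new method). What may go wrong: acylation at the enaminone or phenol oxygen in place of carbon, proton transfer from the acidic malonyl C–H of 11 to the basic diene, or failure of the second, ring-closing acylation at the hindered centre. The fallback uses known chemistry and makes the bridge last. It sets out from aldehyde 6. Commercial 1-(2,4,6-trihydroxyphenyl)butan-1-one F1 would be geminally C-methylated (NaOMe, MeI, MeOH, 0 °C to rt) to 2-butanoyl-3,5-dihydroxy-4,4-dimethylcyclohexa-2,5-dien-1-one F2 (butyrylfilicinic acid). An organocatalytic reductive Knoevenagel alkylation of F2 with 6 (L-proline cat., Hantzsch ester, CH2Cl2, rt) should then pass through the alkylidene triketone 2-butanoyl-4-[(3-butanoyl-2,6-dihydroxy-4-methoxy-5-methylphenyl)methylidene]-3-hydroxy-6,6-dimethylcyclohex-2-ene-1,5-dione F3, which is reduced in the flask. The fallback comes back to the route at 20.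

Step 9. What may go wrong: competing γ-deprotonation at the propyl methylene, incomplete deprotonation of the hindered methine, or hydrolysis of the diene on handling. The fallback fixes the enolate position by where a hydride adds instead of by which proton is removed. It sets out from pent-1-yne 12, which would be coupled under the conditions of step 7 with 2-methylprop-2-enoyl chloride F4 to give 2-methyloct-1-en-4-yn-3-one F5. Pyrrolidine (1.0 equiv, EtOH, 0 °C) should add to the ynone terminus to give (4E)-2-methyl-5-(pyrrolidin-1-yl)octa-1,4-dien-3-one F6. Conjugate reduction of the isopropenyl ketone (Li[HB(s-Bu)3], THF, −78 °C) would then give the lithium dienolate 16 regiospecifically, and trapping with TBSCl as in step 9 comes back to the route at 17.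

Step 2. What may go wrong: over-methylation and loss of site selectivity between the para and the two ortho hydroxyls, with some C-methylation of the electron-rich ring. The fallback replaces selective alkylation by selective dealkylation. It sets out from 3, which would be exhaustively O-methylated (Me2SO4 in excess, K2CO3, acetone, reflux) to 2,4,6-trimethoxy-3-methylbenzaldehyde F7. Chelation-directed cleavage of the two methyl ethers ortho to the formyl group (BCl3 in excess, CH2Cl2, 0 °C to rt) should leave the para ether untouched and comes back to the route at 4.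

## Further compounds

F1 | step 10 | 1-(2,4,6-trihydroxyphenyl)butan-1-one | CCCC(=O)c1c(O)cc(O)cc1O
F2 | step 10 | 2-butanoyl-3,5-dihydroxy-4,4-dimethylcyclohexa-2,5-dien-1-one (butyrylfilicinic acid) | CCCC(=O)C1=C(O)C=C(O)C(C)(C)C1=O
F3 | step 10 | 2-butanoyl-4-[(3-butanoyl-2,6-dihydroxy-4-methoxy-5-methylphenyl)methylidene]-3-hydroxy-6,6-dimethylcyclohex-2-ene-1,5-dione | CCCC(=O)C1=C(O)C(=Cc2c(O)c(C)c(OC)c(C(=O)CCC)c2O)C(=O)C(C)(C)C1=O
F4 | step 9 | 2-methylprop-2-enoyl chloride | C=C(C)C(=O)Cl
F5 | step 9 | 2-methyloct-1-en-4-yn-3-one | CCCC#CC(=O)C(C)=C
F6 | step 9 | (4E)-2-methyl-5-(pyrrolidin-1-yl)octa-1,4-dien-3-one | C=C(C)C(=O)/C=C(\CCC)N1CCCC1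
F7 | step 2 | 2,4,6-trimethoxy-3-methylbenzaldehyde | O=Cc1c(OC)c(C)c(OC)cc1OC
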